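(The numbers of this flask are invented; no experiment stands behind them.)

Write the balance of the reagent, counting what each adduct has cost it.

common to all: time 2.0 min
- west: substrate 21 mM; reagent 16.8 mM (fed, over 5.0 s); all else is in the flask from the start; the feed brings no volume worth counting
- north-east: substrate 21 mM; reagent 16.8 mM; everything together at the start
- south-west: substrate 21 mM (in portions, 5, over 50 s); reagent 16.8 mM; first portion at the start, last at 50 s
- east: substrate 21 mM; reagent 16.8 mM (fed, over 50 s); all else is in the flask from the start; the feed brings no volume worth counting
- south: substrate 21 mM (fed, over 50 s); reagent 16.8 mM; all else is in the flask from the start; the feed brings no volume worth counting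

    reagent + mono adduct → bis adduct + by-product (k1 = 1.08 M⁻¹ s⁻¹)
    reagent + bis adduct → tris adduct + by-product (k2 = 25.4 M⁻¹ s⁻¹)
    substrate + reagent → mono adduct + by-product (k3 = 16.4 M⁻¹ s⁻¹)
    substrate ⇌ dormant form (K4 = 0.73, k4 = 0.216 s⁻¹)

1. the best flask by share of tris adduct in tris adduct plus bis adduct; "all alike" if 1.5 percentage points covers them all (west / north-east / south-west / east / south / all alike)
2. share of tris adduct in tris adduct plus bis adduct at the end, west
3. share of tris adduct in tris adduct plus bis adduct at the end, north-east
4. share of tris adduct in tris adduct plus bis adduct at the end, south-west
5. share of tris adduct in tris adduct plus bis adduct at the end, east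
6. share of tris adduct in tris adduct plus bis adduct at the end, south

The reagent is charged in the smaller amount, 16.8 mM against 21 mM of substrate, so it is the limiting reagent. Once it is used up, its balance reads [mono adduct] + 2[bis adduct] + 3[tris adduct] = 16.8 mM.

Two chemists dispute what that balance allows. Ines says the manner of adding is a detail: at equal concentrations the reagent takes substrate 15.2 times faster than mono adduct, the same competition runs in each flask, and the shares come out alike.

Tom counts the dose, the integral of [reagent] over time. Each step that makes an adduct carries [reagent] as a factor, so the dose is their common clock, and a slow reagent feed stretches real time while the ratios of those steps stay as they were. He grants Ines west, north-east and east, which he counts as nearly one flask on that clock, but not the flasks where substrate arrives late.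

His rule goes like this. Bis adduct rests near 0.0425 of [mono adduct], and mono adduct moves on in proportion to k1 times the dose it meets after it is made. The k1 cancels, and the share is one minus the inverse of N, the number of bis adduct lifetimes in the dose a mono adduct sees after its making.

For west, north-east and east I take substrate and dormant form as balanced, so a fraction 0.578 is free. Bringing the pool down by 16.8 mM, as if the reagent stopped at mono adduct, then takes a dose of about 170 mM·s. A mono adduct made halfway sees half of that, so N is 2.16 and my share is 53.7%.

For south and south-west I let [reagent] fall roughly straight to nothing over 50 s while mono adduct builds. The dose is then 420 mM·s, and a third of it comes after making, so N is 3.56 and my share is 71.9%.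

The forecast gives 57% for west, 52% for north-east, 60% for east, 57% for south and 56% for south-west; it names east as best, with “the substrate-fed flasks in between”.

The simulation gives 60.5% in north-east, 62.1% in west, 61.5% in east, 79.6% in south and 81.9% in south-west, so south-west is best, and Ines's view stands among the first three, within 1.6 percentage points. Mean [reagent] over the first 50 s reads 8.75 mM in south and 2.38 mM in north-east, doses of 438 mM·s and 119 mM·s. The south reading makes N 3.71, a share of 73.0%. The neighbour of south-west with 5.3 mM of substrate keeps 35.1% of its reagent at 2.00 min; that [reagent], counted over the time after the last portion, makes N 10.5, a share of 90.5%, and that flask reads 96.2%.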